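| setting | summer | autumn | winter | Saturday's | Monday's | Tuesday's | Wednesday's | Sunday's |
|---|---|---|---|---|---|---|---|---|
| starting material | 26 mM | 26 mM | 26 mM | 26 mM | 26 mM | 26 mM (fed, over 12 h) | 26 mM | 26 mM (fed, over 12 h) |
| coupling partner | 24.7 mM | 12 mM | 19 mM | 24.7 mM (fed, over 3.0 h) | 24.7 mM (fed, over 12 h) | 24.7 mM | 24.7 mM | 24.7 mM |
| free catalyst | 22 µM | 22 µM | 22 µM | 22 µM | 22 µM | 22 µM | 22 µM | 22 µM |
| temperature | 85 °C | 96 °C | 85 °C | 90 °C | 90 °C | 90 °C |  |  |
| remark | run made earlier | run made earlier | run made earlier | all else is in the flask from the start; the feed brings no volume worth counting | all else is in the flask from the start; the feed brings no volume worth counting | all else is in the flask from the start; the feed brings no volume worth counting | everything together at the start at 60 °C, warmed to 90 °C at 12 h | the addition at 60 °C, then warmed to 90 °C; the feed brings no volume worth counting |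
| time |  |  |  | 20 h | 20 h | 20 h | 20 h | 20 h |

| run | time / h | target / % |
|---|---|---|
| summer | 1.00 | 7.5 |
| summer | 1.33 | 8.9 |
| summer | 2.00 | 14.1 |
| summer | 3.00 | 20.6 |
| summer | 5.00 | 30.9 |
| summer | 8.00 | 42.8 |
| summer | 12.0 | 58.3 |
| autumn | 1.00 | 14.5 |
| autumn | 3.00 | 35.3 |
| autumn | 6.00 | 46.2 |
| autumn | 8.00 | 46.6 |
| autumn | 12.0 | 45.9 |
| autumn | 15.0 | 47.0 |
| autumn | 20.0 | 47.1 |
| winter | 3.00 | 19.9 |
| winter | 6.00 | 35.0 |
| winter | 8.00 | 43.0 |
| winter | 12.0 | 57.0 |
| winter | 15.0 | 66.2 |
| winter | 20.0 | 71.5 |

(standard deviation of a reading: 0.5 percentage points)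



- the flask with the highest amount of target, in percent of the starting material charged ("all alike" if they lie within 1.5 percentage points) (Saturday's / Monday's / Tuesday's / Wednesday's / Sunday's / all alike)
- final target, as a percentage of the starting material charged, in Saturday's
- final target, as a percentage of the starting material charged, in Monday's
- final target, as a percentage of the starting material charged, in Tuesday's
- final target, as a percentage of the starting material charged, in Wednesday's
- final target, as a percentage of the starting material charged, in Sunday's

- These flasks are to be ranked by counting catalyst turnovers instead of fitting an order in starting material, and the count begins from the charge. A turnover is one passage of a catalyst molecule through its cycle. Coupling partner is the limiting reagent, its charge being smaller than that of starting material, so target has a ceiling of 95.0% of the starting material charged, which costs 1120 turnovers per catalyst. The autumn run shows such a ceiling, standing at 47.1% at 20.0 h against its 46.2%.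
- The summer run supplies the count: 689 turnovers by 12.0 h, and 45.8 h⁻¹ over its last stretch. The winter run, with less coupling partner, reads 57.0% at that time against 58.3%, so the summer count is taken for both charges while below the ceiling.
- Rate constants rise with temperature, and the first-hour readings, 7.5% in the summer run and 14.5% in the autumn run, give a reading of 65.9 kJ mol⁻¹ for the activation energy, provided that the smaller coupling partner charge of the autumn run is set aside, as the winter run suggests. The weight of an hour at 90 °C, against an hour at 85 °C, is therefore 1.36, and the weight of an hour at 60 °C is 0.190.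
- The catalyst clock is the time in a flask with each hour weighted so, in hours at 85 °C: Wednesday's and Sunday's each get 13.1 h, while Saturday's, Monday's and Tuesday's each get 27.1 h. The clock takes no account of feeding, and that is the wager in this reckoning.
- Extending the summer count at 45.8 h⁻¹ gives Wednesday's and Sunday's 741 turnovers, or 62.7% of the charge. Saturday's, Monday's and Tuesday's get 1380, which is more than the 1120 required, so those flasks are reckoned close to the ceiling.
- The forecast named Saturday's with 87%, then Monday's 86%, Tuesday's 74%, which is below the ceiling this reckoning approaches, Wednesday's 62% and Sunday's 59%, noting “Saturday and Monday are effectively tied”.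
- Saturday's comes out highest at 92.0%, followed by Tuesday's 89.8%, Monday's 89.5%, Wednesday's 62.5% and Sunday's 62.2%. Left ten times as long, Sunday's holds 95.0% target at 200 h. Wednesday's and Sunday's share the clock of 13.1 h and end 0.3 percentage points apart, although Sunday's starting material was fed and Wednesday's was all there from the start.

    catalyst intermediate D → free catalyst + target (k = 180 h⁻¹, Ea = 85.0 kJ mol⁻¹)
    catalyst intermediate B → catalyst intermediate C (k = 15000 h⁻¹, Ea = 84.0 kJ mol⁻¹)
    catalyst intermediate C ⇌ released group + catalyst intermediate D (K = 0.00880 M, k = 1900 h⁻¹, Ea = 89.0 kJ mol⁻¹, ΔH = −1.00 kJ mol⁻¹)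
    released group → by-product carried off (k = 0.0240 h⁻¹, Ea = 124 kJ mol⁻¹)
    starting material + catalyst intermediate A ⇌ catalyst intermediate B (K = 74.0 M⁻¹, k = 2.40 × 10⁵ M⁻¹ h⁻¹, Ea = 37.0 kJ mol⁻¹, ΔH = −5.00 kJ mol⁻¹)
    coupling partner + free catalyst ⇌ catalyst intermediate A (K = 40.0 M⁻¹, k = 1.70 × 10⁵ M⁻¹ h⁻¹, Ea = 59.0 kJ mol⁻¹, ΔH = −8.00 kJ mol⁻¹)
    (constants at 90 °C)

- The neighbour of Sunday's with 15 mM of coupling partner keeps the clock of 13.1 h, but its ceiling of 57.7% lies below the count's 62.7%, so the reckoning gives 57.7%. The computed flask gives 55.0%, with 45% of the starting material left unbound.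

(The runs come from a simulation from invented constants; scatter was added.)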